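**Strategy**

Ring A (chromanone numbering) is traced back to an aromatic phloroglucinol and assembled in one thermal cascade from two fragments: a 3-siloxycyclobutenone carrying the pinene-derived cyclobutylmethyl group (future C4a, C5, C6, C8a) and a siloxyalkyne carrying the benzylic chain (future C7, C8). This step forms C8–C8a and C6–C7, closes ring A and places all six substituents by connectivity. It exploits the fact that, of the three ring A oxygens, only O1 must differ from those on C5 and C7: the ketene-derived oxygen emerges as the one free phenol, flanked by C8 and the only unsubstituted carbon, C4a. Ring B, the C6 prenyl group and dearomatisation follow.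

Key step: step 10

Assumption: the ligand antipodes named in steps 6 and 16 and the choice of quinine over quinidine in step 14 are those expected to give the configurations drawn; should a first run show the opposite sense, the mirror-image ligand or quinidine is used with no other change.

Design remarks: the oxygens on C5 and C7 are both carried as triisopropylsilyl ethers because they are unmasked together. No strong Brønsted or Lewis acid is used once the isopropenylcyclobutane exists. The carboxylic acid is freed before ring A is dearomatised. Purchased building blocks are (−)-α-pinene, benzylidene Meldrum's acid and ethynyltrimethylsilane; ketene is generated from acetone.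

Abbreviations: Cb = (1R,3S)-2,2-dimethyl-3-(prop-1-en-2-yl)cyclobutyl, ring substituents cis; TIPS = triisopropylsilyl.

**Route**

Step 1
Reactants: 1 (1S,5S)-(−)-α-pinene
Product: 2 2-[(1R,3R)-3-acetyl-2,2-dimethylcyclobutyl]acetic acid (cis-pinonic acid)
Conditions: RuCl3 (cat.), NaIO4, CCl4/MeCN/H2O, rt
Reagents that add atoms: sodium periodate, [Na+].[O-]I(=O)(=O)=O
Why: Catalytic ruthenium tetroxide cleaves the trisubstituted ring alkene (oxidative C=C cleavage) to the methyl ketone and the carboxylic acid, and the two bridgehead stereocentres of the terpene become the cis-1,3-disubstituted cyclobutane carbons without being touched.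

Step 2
Reactants: 2 cis-pinonic acid
Product: 3 ethyl 2-[(1R,3R)-3-acetyl-2,2-dimethylcyclobutyl]acetate
Conditions: EtI, K2CO3, DMF, rt
Reagents that add atoms: iodoethane, CCI
Why: Carboxylate O-alkylation (SN2 esterification) under mild carbonate base supplies the ethyl ester needed for homologation without epimerising the acetyl-bearing ring carbon.

Step 3
Reactants: 3 ethyl cis-pinonate
Product: 4 ethyl 2-[(1R,3S)-2,2-dimethyl-3-(prop-1-en-2-yl)cyclobutyl]acetate
Conditions: Ph3PCH3Br, KOt-Bu, THF, 0 °C → rt
Reagents that add atoms: methyltriphenylphosphonium bromide, C[P+](c1ccccc1)(c1ccccc1)c1ccccc1.[Br-]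
Why: Wittig methylenation is selective for the ketone over the ester and, run cold without excess ylide, is expected to leave the adjacent enolisable ring carbon and hence the cis relationship intact.

Step 4
Reactants: 4 ethyl Cb-acetate
Product: 7 [(3-Cb-prop-1-yn-1-yl)oxy]triisopropylsilane, via dibromo enolate 5 (not isolated), via lithium ynolate 6 (not isolated)
Conditions: CH2Br2, lithium 2,2,6,6-tetramethylpiperidide, THF, −78 °C; LiN(SiMe3)2; s-BuLi, −78 → 20 °C; i-Pr3SiCl, −78 → 20 °C
Reagents that add atoms: dibromomethane, BrCBr; chlorotriisopropylsilane, CC(C)[Si](Cl)(C(C)C)C(C)C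
Why: Kowalski ester homologation stopped at the ynolate: dibromomethyllithium adds to the ester, the dibromo enolate undergoes bromine–lithium exchange and 1,2-shift of the alkyl group, and the hindered chlorosilane silylates the ynolate on oxygen, the substrate having no other acidic or electrophilic site.

Step 5
Reactants: 7 siloxyalkyne of the cyclobutane fragment
Product: 8 2-(Cb-methyl)-3-(TIPS-oxy)cyclobut-2-en-1-one
Conditions: ketene (gas stream from pyrolysis of acetone), CH2Cl2, 0 °C → rt
Reagents that add atoms: ketene, C=C=O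
Why: Thermal [2+2] cycloaddition of ketene to the electron-rich siloxyalkyne, the alkyne carbon remote from oxygen attacking the ketene carbonyl carbon, gives the 2-alkyl-3-siloxycyclobutenone as a single regioisomer, while the unactivated isopropenyl group is inert to ketene itself.

Step 6
Reactants: 9 5-benzylidene-2,2-dimethyl-1,3-dioxane-4,6-dione (benzylidene Meldrum's acid); 10 ethynyltrimethylsilane
Product: 11 2,2-dimethyl-5-[(1S)-1-phenyl-3-(trimethylsilyl)prop-2-yn-1-yl]-1,3-dioxane-4,6-dione
Conditions: Rh(acac)(C2H4)2 (cat.), (R)-3,5-Xyl-MeO-BIPHEP (cat.), dioxane, rt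
Reagents that add atoms: none
Why: Rhodium-catalysed asymmetric conjugate alkynylation of an alkylidene Meldrum's acid: the bisphosphine-bound rhodium acetylide adds to one face of the doubly activated benzylidene acceptor and so sets the benzylic centre (S) under ligand control, the silyl cap preventing alkyne dimerisation.

Step 7
Reactants: 11 alkynylated Meldrum's acid
Product: 13 tert-butyl (3S)-3-phenyl-5-(trimethylsilyl)pent-4-ynoate, via malonic half-ester 12 (not isolated)
Conditions: t-BuOH, 85 °C; then Cu2O (cat.), MeCN, 80 °C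
Reagents that add atoms: tert-butanol, CC(C)(C)O
Why: Thermal alcoholysis of the Meldrum's acid ring with loss of acetone followed by Cu2O-catalysed decarboxylation of the malonic half-ester (whose extra stereocentre is lost again) delivers the bulky ester directly, the benzylic centre lying β to both carboxyl groups and therefore not enolisable.

Step 8
Reactants: 13 silylalkyne ester
Product: 14 tert-butyl (3R)-3-phenylpent-4-ynoate
Conditions: K2CO3 (cat.), MeOH, 0 °C
Reagents that add atoms: none
Why: Base-catalysed methanolysis of the C(sp)–Si bond (protodesilylation) proceeds under conditions too mild to transesterify the tert-butyl ester or to isomerise the benzylic propargylic centre, whose descriptor changes to R only because ethynyl ranks below phenyl.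

Step 9
Reactants: 14 terminal alkyne ester
Product: 16 tert-butyl (3S)-3-phenyl-5-(TIPS-oxy)pent-4-ynoate, via lithium ynolate 15 (not isolated)
Conditions: LiN(SiMe3)2 (1.0 equiv), THF, −78 °C; t-BuOOLi (pre-formed from t-BuOOH and LiN(SiMe3)2), −78 → 0 °C; i-Pr3SiOTf, −78 °C
Reagents that add atoms: tert-butyl hydroperoxide, CC(C)(C)OO; triisopropylsilyl trifluoromethanesulfonate, CC(C)[Si](OS(=O)(=O)C(F)(F)F)(C(C)C)C(C)C
Why: Acetylide oxygenation: the lithium acetylide attacks the peroxide oxygen of t-BuOOLi to give the ynolate, which the hindered silyl triflate traps on oxygen, one equivalent of amide base residing on the more acidic alkyne C–H and the tert-butyl ester resisting both enolisation and addition, so that the stereocentre is not touched.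

Step 10
Reactants: 8 siloxycyclobutenone (1.2 equiv); 16 siloxyalkyne
Product: 20 tert-butyl (3S)-3-[3-(Cb-methyl)-6-hydroxy-2,4-bis(TIPS-oxy)phenyl]-3-phenylpropanoate, via vinylketene 17 (not isolated), via vinylcyclobutenone 18 (not isolated), via dienylketene 19 (not isolated)
Conditions: toluene (1 M, degassed), 80 → 110 °C
Reagents that add atoms: none
Why: Heating opens cyclobutenone 8 by 4π electrocyclic cleavage of its C1–C4 bond to vinylketene 17, whose carbonyl carbon is attacked by the electron-rich alkyne carbon of 16 remote from oxygen in a [2+2] cycloaddition that gives vinylcyclobutenone 18 and forms the future C8–C8a and C6–C7 bonds. A second 4π opening gives dienylketene 19, and ring A, the only ring formed, closes by thermal 6π electrocyclisation between the ketene carbon and the terminal methylene, followed by tautomerisation to phenol 20. The closest known reaction type is the Danheiser benzannulation of cyclobutenones with siloxyalkynes. No stereocentre of 20 is created: the quaternary centre of 18 arises without control and vanishes on ring opening, and the benzylic centre is a spectator that no intermediate makes acidic or planar in the neutral medium. The one selectivity required, the orientation of the [2+2] step, is secured by the oxygen polarisation of the alkyne, so that C8 carries the benzylic chain, C6 the cyclobutylmethyl group and only the ketene-derived oxygen, the future O1, is left unprotected. The bulky silyl groups retard the 1,3-silyl shift of 16 to a silylketene, the tert-butyl ester resists lactonisation onto the new phenol, and the high concentration favours the alkyne over the pendant isopropenyl group as ketene trap.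

Step 11
Reactants: 20 ring A phenol
Product: 21 tert-butyl (3S)-3-[3-(Cb-methyl)-6-hydroxy-5-iodo-2,4-bis(TIPS-oxy)phenyl]-3-phenylpropanoate
Conditions: N-iodosuccinimide, CH2Cl2, −20 → 0 °C, dark
Reagents that add atoms: N-iodosuccinimide, O=C1CCC(=O)N1I
Why: Electrophilic aromatic iodination of the free phenol takes place at C4a, the only unsubstituted ring position and ortho to the hydroxyl, much faster than any reaction of the reagent with the isolated alkene.

Step 12
Reactants: 21 iodophenol
Product: 22 2-[(1S)-3-tert-butoxy-3-oxo-1-phenylpropyl]-4-(Cb-methyl)-6-iodo-3,5-bis(TIPS-oxy)phenyl (2E)-2-methylbut-2-enoate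
Conditions: NaH, THF, 0 °C; (E)-2-methylbut-2-enoyl chloride, 0 °C → rt
Reagents that add atoms: (E)-2-methylbut-2-enoyl chloride (tigloyl chloride), C/C=C(\C)C(Cl)=O
Why: O-Acylation of the pre-formed sodium phenoxide with the acid chloride (esterification) avoids amine bases that could deconjugate the tigloyl unit through a vinylketene, and one equivalent of hydride does not enolise the tert-butyl ester.

Step 13
Reactants: 22 iodoaryl tiglate
Product: 24 tert-butyl (3S)-3-[3-(Cb-methyl)-6-hydroxy-5-[(2E)-2-methylbut-2-enoyl]-2,4-bis(TIPS-oxy)phenyl]-3-phenylpropanoate, via aryllithium 23 (not isolated)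
Conditions: n-BuLi (1.05 equiv), THF, −100 → −78 °C; AcOH, −78 °C
Reagents that add atoms: none
Why: Anionic Fries rearrangement triggered by iodine–lithium exchange: exchange at −100 °C outruns addition of butyllithium to either ester, and the aryllithium at C4a attacks the neighbouring ester carbonyl intramolecularly (1,3 O→C acyl shift) faster than silicon can migrate from the flanking silyl ether, regenerating the O1 phenol next to the new enone.

Step 14
Reactants: 24 hydroxyaryl tigloyl ketone
Product: 26 tert-butyl (3S)-3-[(2R,3R)-6-(Cb-methyl)-2,3-dimethyl-4-oxo-5,7-bis(TIPS-oxy)-3,4-dihydro-2H-chromen-8-yl]-3-phenylpropanoate, via cis epimer 25 (not isolated)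
Conditions: quinine (20 mol%), chlorobenzene, rt; then Et3N, 40 °C
Reagents that add atoms: none
Why: Cinchona-alkaloid-catalysed intramolecular oxa-Michael addition: the quinuclidine nitrogen activates the O1–H while the alkaloid hydroxyl binds the enone, so that the only free phenol adds to one face of the tigloyl β-carbon and sets C2 (R) under catalyst control, after which C3, α to the ketone, equilibrates through the enol to the more stable trans (3R) arrangement.

Step 15
Reactants: 26 trans-chromanone
Product: 28 (3S)-3-[(2R,3R)-6-(Cb-methyl)-5,7-dihydroxy-2,3-dimethyl-4-oxo-3,4-dihydro-2H-chromen-8-yl]-3-phenylpropanoic acid, via trimethylsilyl ester 27 (not isolated)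
Conditions: Me3SiOTf, 2,6-lutidine, CH2Cl2, 0 °C; then Bu4NF, AcOH, THF, 0 °C → rt
Reagents that add atoms: none
Why: The silyl triflate buffered by a hindered pyridine converts the tert-butyl ester into a silyl ester with loss of isobutene under non-protic conditions that spare the isopropenylcyclobutane, and buffered fluoride then removes that silyl ester and both aryl silyl ethers (desilylation) without opening ring B.

Step 16
Reactants: 28 dihydroxychromanone acid
Product: 29 (3S)-3-[(2R,3R,6R)-6-(Cb-methyl)-5-hydroxy-2,3-dimethyl-6-(3-methylbut-2-en-1-yl)-4,7-dioxo-3,4,6,7-tetrahydro-2H-chromen-8-yl]-3-phenylpropanoic acid (CNP0103716.3)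
Conditions: Pd2(dba)3·CHCl3 (2.5 mol%), N,N'-[(1R,2R)-cyclohexane-1,2-diyl]bis[2-(diphenylphosphanyl)benzamide] (7.5 mol%), prenyl acetate (1.2 equiv), Et3N (2.5 equiv), THF, 0 °C → rt; aq. citric acid
Reagents that add atoms: 3-methylbut-2-en-1-yl acetate (prenyl acetate), CC(=O)OCC=C(C)C
Why: Proposed new method: zerovalent palladium ionises prenyl acetate to a π-prenyl complex held in the chiral pocket of the diamide bisphosphine, the triethylammonium C7 phenoxide of 28 attacks its unsubstituted terminus through C6, the ring carbon flanked by two oxygens and less hindered than C8, the facial choice at the planar nucleophile (which the remote stereocentres cannot make) being imposed by the ligand to set C6 (R), while O-prenylated products including the prenyl ester of the acid re-ionise under the catalyst and drain into the irreversible C–C product; the closest known reaction types are the palladium-catalysed asymmetric allylic dearomatisation of naphthols and the base-mediated alkylative dearomatisation of acylphloroglucinols.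

**Compound list**

1 | (1S,5S)-(−)-α-pinene, (1S,5S)-2,6,6-trimethylbicyclo[3.1.1]hept-2-ene | CC1=CC[C@H]2C[C@@H]1C2(C)C | starting material
2 | 2-[(1R,3R)-3-acetyl-2,2-dimethylcyclobutyl]acetic acid (cis-pinonic acid) | CC(=O)[C@@H]1C[C@H](CC(=O)O)C1(C)C | intermediate
3 | ethyl 2-[(1R,3R)-3-acetyl-2,2-dimethylcyclobutyl]acetate | CC(=O)[C@@H]1C[C@H](CC(=O)OCC)C1(C)C | intermediate
4 | ethyl 2-[(1R,3S)-2,2-dimethyl-3-(prop-1-en-2-yl)cyclobutyl]acetate | C=C(C)[C@@H]1C[C@H](CC(=O)OCC)C1(C)C | intermediate
5 | lithium 1,1-dibromo-3-Cb-prop-1-en-2-olate (not isolated) | C=C(C)[C@@H]1C[C@H](CC([O-])=C(Br)Br)C1(C)C.[Li+] | intermediate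
6 | lithium 3-Cb-prop-1-yn-1-olate (not isolated) | C=C(C)[C@@H]1C[C@H](CC#C[O-])C1(C)C.[Li+] | intermediate
7 | [(3-Cb-prop-1-yn-1-yl)oxy]triisopropylsilane | C=C(C)[C@@H]1C[C@H](CC#CO[Si](C(C)C)(C(C)C)C(C)C)C1(C)C | intermediate
8 | 2-(Cb-methyl)-3-(TIPS-oxy)cyclobut-2-en-1-one | C=C(C)[C@@H]1C[C@H](CC2=C(O[Si](C(C)C)(C(C)C)C(C)C)CC2=O)C1(C)C | intermediate
9 | 5-benzylidene-2,2-dimethyl-1,3-dioxane-4,6-dione | CC1(C)OC(=O)C(=Cc2ccccc2)C(=O)O1 | starting material
10 | ethynyltrimethylsilane | C#C[Si](C)(C)C | starting material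
11 | 2,2-dimethyl-5-[(1S)-1-phenyl-3-(trimethylsilyl)prop-2-yn-1-yl]-1,3-dioxane-4,6-dione | C[Si](C)(C)C#C[C@@H](C1C(=O)OC(C)(C)OC1=O)c1ccccc1 | intermediate
12 | 3-tert-butoxy-3-oxo-2-[(1S)-1-phenyl-3-(trimethylsilyl)prop-2-yn-1-yl]propanoic acid (both C2 epimers; not isolated) | C[Si](C)(C)C#C[C@@H](C(C(=O)O)C(=O)OC(C)(C)C)c1ccccc1 | intermediate
13 | tert-butyl (3S)-3-phenyl-5-(trimethylsilyl)pent-4-ynoate | C[Si](C)(C)C#C[C@@H](CC(=O)OC(C)(C)C)c1ccccc1 | intermediate
14 | tert-butyl (3R)-3-phenylpent-4-ynoate | C#C[C@@H](CC(=O)OC(C)(C)C)c1ccccc1 | intermediate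
15 | lithium (3S)-5-tert-butoxy-5-oxo-3-phenylpent-1-yn-1-olate (not isolated) | [Li+].[O-]C#C[C@@H](CC(=O)OC(C)(C)C)c1ccccc1 | intermediate
16 | tert-butyl (3S)-3-phenyl-5-(TIPS-oxy)pent-4-ynoate | CC(C)[Si](C(C)C)(C(C)C)OC#C[C@@H](CC(=O)OC(C)(C)C)c1ccccc1 | intermediate
17 | 2-(Cb-methyl)-3-(TIPS-oxy)buta-1,3-dien-1-one (vinylketene; not isolated) | C=C(C)[C@@H]1C[C@H](CC(=C=O)C(=C)O[Si](C(C)C)(C(C)C)C(C)C)C1(C)C | intermediate
18 | tert-butyl (3S)-3-{3-(Cb-methyl)-4-oxo-2-(TIPS-oxy)-3-[1-(TIPS-oxy)ethenyl]cyclobut-1-en-1-yl}-3-phenylpropanoate (both epimers at the ring quaternary carbon; not isolated) | C=C(C)[C@@H]1C[C@H](CC2(C(=C)O[Si](C(C)C)(C(C)C)C(C)C)C(=O)C([C@@H](CC(=O)OC(C)(C)C)c3ccccc3)=C2O[Si](C(C)C)(C(C)C)C(C)C)C1(C)C | intermediate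
19 | tert-butyl (3S,5E)-6-(Cb-methyl)-4-(oxomethylidene)-3-phenyl-5,7-bis(TIPS-oxy)octa-5,7-dienoate (dienylketene; not isolated) | C=C(C)[C@@H]1C[C@H](CC(/C(=C)O[Si](C(C)C)(C(C)C)C(C)C)=C(O[Si](C(C)C)(C(C)C)C(C)C)/C(=C=O)[C@@H](CC(=O)OC(C)(C)C)c2ccccc2)C1(C)C | intermediate
20 | tert-butyl (3S)-3-[3-(Cb-methyl)-6-hydroxy-2,4-bis(TIPS-oxy)phenyl]-3-phenylpropanoate | C=C(C)[C@@H]1C[C@H](Cc2c(O[Si](C(C)C)(C(C)C)C(C)C)cc(O)c([C@@H](CC(=O)OC(C)(C)C)c3ccccc3)c2O[Si](C(C)C)(C(C)C)C(C)C)C1(C)C | intermediate
21 | tert-butyl (3S)-3-[3-(Cb-methyl)-6-hydroxy-5-iodo-2,4-bis(TIPS-oxy)phenyl]-3-phenylpropanoate | C=C(C)[C@@H]1C[C@H](Cc2c(O[Si](C(C)C)(C(C)C)C(C)C)c(I)c(O)c([C@@H](CC(=O)OC(C)(C)C)c3ccccc3)c2O[Si](C(C)C)(C(C)C)C(C)C)C1(C)C | intermediate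
22 | 2-[(1S)-3-tert-butoxy-3-oxo-1-phenylpropyl]-4-(Cb-methyl)-6-iodo-3,5-bis(TIPS-oxy)phenyl (2E)-2-methylbut-2-enoate | C=C(C)[C@@H]1C[C@H](Cc2c(O[Si](C(C)C)(C(C)C)C(C)C)c(I)c(OC(=O)/C(C)=C/C)c([C@@H](CC(=O)OC(C)(C)C)c3ccccc3)c2O[Si](C(C)C)(C(C)C)C(C)C)C1(C)C | intermediate
23 | aryllithium from 22, lithium in place of iodine at C4a (not isolated) | C=C(C)[C@@H]1C[C@H](Cc2c(O[Si](C(C)C)(C(C)C)C(C)C)c([Li])c(OC(=O)/C(C)=C/C)c([C@@H](CC(=O)OC(C)(C)C)c3ccccc3)c2O[Si](C(C)C)(C(C)C)C(C)C)C1(C)C | intermediate
24 | tert-butyl (3S)-3-[3-(Cb-methyl)-6-hydroxy-5-[(2E)-2-methylbut-2-enoyl]-2,4-bis(TIPS-oxy)phenyl]-3-phenylpropanoate | C=C(C)[C@@H]1C[C@H](Cc2c(O[Si](C(C)C)(C(C)C)C(C)C)c(C(=O)/C(C)=C/C)c(O)c([C@@H](CC(=O)OC(C)(C)C)c3ccccc3)c2O[Si](C(C)C)(C(C)C)C(C)C)C1(C)C | intermediate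
25 | tert-butyl (3S)-3-[(2R,3S)-6-(Cb-methyl)-2,3-dimethyl-4-oxo-5,7-bis(TIPS-oxy)-3,4-dihydro-2H-chromen-8-yl]-3-phenylpropanoate (cis; not isolated) | C=C(C)[C@@H]1C[C@H](Cc2c(O[Si](C(C)C)(C(C)C)C(C)C)c3C(=O)[C@@H](C)[C@@H](C)Oc3c([C@@H](CC(=O)OC(C)(C)C)c4ccccc4)c2O[Si](C(C)C)(C(C)C)C(C)C)C1(C)C | intermediate
26 | tert-butyl (3S)-3-[(2R,3R)-6-(Cb-methyl)-2,3-dimethyl-4-oxo-5,7-bis(TIPS-oxy)-3,4-dihydro-2H-chromen-8-yl]-3-phenylpropanoate (trans) | C=C(C)[C@@H]1C[C@H](Cc2c(O[Si](C(C)C)(C(C)C)C(C)C)c3C(=O)[C@H](C)[C@@H](C)Oc3c([C@@H](CC(=O)OC(C)(C)C)c4ccccc4)c2O[Si](C(C)C)(C(C)C)C(C)C)C1(C)C | intermediate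
27 | trimethylsilyl (3S)-3-[(2R,3R)-6-(Cb-methyl)-2,3-dimethyl-4-oxo-5,7-bis(TIPS-oxy)-3,4-dihydro-2H-chromen-8-yl]-3-phenylpropanoate (not isolated) | C=C(C)[C@@H]1C[C@H](Cc2c(O[Si](C(C)C)(C(C)C)C(C)C)c3C(=O)[C@H](C)[C@@H](C)Oc3c([C@@H](CC(=O)O[Si](C)(C)C)c4ccccc4)c2O[Si](C(C)C)(C(C)C)C(C)C)C1(C)C | intermediate
28 | (3S)-3-[(2R,3R)-6-(Cb-methyl)-5,7-dihydroxy-2,3-dimethyl-4-oxo-3,4-dihydro-2H-chromen-8-yl]-3-phenylpropanoic acid | C=C(C)[C@@H]1C[C@H](Cc2c(O)c3C(=O)[C@H](C)[C@@H](C)Oc3c([C@@H](CC(=O)O)c4ccccc4)c2O)C1(C)C | intermediate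
29 | (3S)-3-[(2R,3R,6R)-6-{[(1R,3S)-2,2-dimethyl-3-(prop-1-en-2-yl)cyclobutyl]methyl}-5-hydroxy-2,3-dimethyl-6-(3-methylbut-2-en-1-yl)-4,7-dioxo-3,4,6,7-tetrahydro-2H-chromen-8-yl]-3-phenylpropanoic acid | C=C(C)[C@@H]1C[C@H](C[C@@]2(CC=C(C)C)C(=O)C([C@@H](CC(=O)O)c3ccccc3)=C3O[C@H](C)[C@@H](C)C(=O)C3=C2O)C1(C)C | target

**Step count and risks**

Total step count: 16. Longest linear sequence: 12 steps (steps 1–5 and 10–16, from α-pinene). The siloxyalkyne branch (steps 6–9) is 4 steps.

The three steps most likely to fail: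

1. Step 16, the one step that goes beyond known chemistry. The ligand may discriminate the two faces of C6 poorly, or the π-allyl may be diverted to oxygen (phenoxide, carboxylate) or to C8. The fallback uses known chemistry and sets out from 28. Alkylative dearomatisation under protic base (KOH, MeOH/H2O, prenyl bromide, 0 °C) is expected to prenylate C6 without facial control, the carboxylate being inert in the protic medium. This would give 29 together with the (6S)-epimer of 29 F1; the two are diastereomers and would be separated by preparative HPLC. The route is rejoined at 29.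

2. Step 10. The vinylketene may be captured intramolecularly by the isopropenyl group, or the siloxyalkyne may undergo silyl shift at the temperature needed to open the siloxycyclobutenone. The fallback generates the same vinylketene 17 at room temperature by the diazo-ketone (photochemical Wolff) variant of the benzannulation, and sets out from 4. Crossed Claisen condensation with the lithium enolate of acetone (LiN(i-Pr)2, acetone, THF, −78 °C) would give 1-Cb-pentane-2,4-dione F2. Regitz diazo transfer (4-acetamidobenzenesulfonyl azide, Et3N, MeCN) would give 3-diazo-1-Cb-pentane-2,4-dione F3. Silylation of the less hindered methyl ketone (i-Pr3SiOTf, Et3N, CH2Cl2, 0 °C) would give 3-diazo-1-Cb-4-(TIPS-oxy)pent-4-en-2-one F4. Irradiation of F4 with 16 (hν, CH2Cl2, rt), then brief warming to 80 °C, would complete the cascade; the route is rejoined at 20.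

3. Step 13. Butyllithium may add to the aryl tiglate (ester cleavage or conjugate addition) in competition with iodine–lithium exchange. The fallback avoids organolithium reagents and sets out from 21. Carbonylative Stille coupling (Pd(PPh3)4 as the source of zerovalent palladium, CO at 1 atm, (E)-tributyl(but-2-en-2-yl)stannane, dioxane, 70 °C, neutral) would install the tigloyl group at C4a directly. The route is rejoined at 24; no new compound arises (F0).

Further compounds
F1 | step 16 | (3S)-3-[(2R,3R,6S)-6-(Cb-methyl)-5-hydroxy-2,3-dimethyl-6-(3-methylbut-2-en-1-yl)-4,7-dioxo-3,4,6,7-tetrahydro-2H-chromen-8-yl]-3-phenylpropanoic acid (C6 epimer of 29) | C=C(C)[C@@H]1C[C@H](C[C@]2(CC=C(C)C)C(=O)C([C@@H](CC(=O)O)c3ccccc3)=C3O[C@H](C)[C@@H](C)C(=O)C3=C2O)C1(C)C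
F2 | step 10 | 1-[(1R,3S)-2,2-dimethyl-3-(prop-1-en-2-yl)cyclobutyl]pentane-2,4-dione | C=C(C)[C@@H]1C[C@H](CC(=O)CC(C)=O)C1(C)C
F3 | step 10 | 3-diazo-1-[(1R,3S)-2,2-dimethyl-3-(prop-1-en-2-yl)cyclobutyl]pentane-2,4-dione | C=C(C)[C@@H]1C[C@H](CC(=O)C(=[N+]=[N-])C(C)=O)C1(C)C
F4 | step 10 | 3-diazo-1-[(1R,3S)-2,2-dimethyl-3-(prop-1-en-2-yl)cyclobutyl]-4-(triisopropylsilyloxy)pent-4-en-2-one | C=C(C)[C@@H]1C[C@H](CC(=O)C(=[N+]=[N-])C(=C)O[Si](C(C)C)(C(C)C)C(C)C)C1(C)C
F0 | step 13 | none | none
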